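**Plan**

- Retrosynthesis (carotenoid numbering, primed atoms on the 2,6,6-trimethylcyclohex-2-enyl ring, ring ε): cut C11=C12 (last Wittig) and C11′=C12′ (first Wittig) to give an ε-C15 phosphonium salt, the C10 trienedial and an enyne-C15 phosphonium salt; cut the enyne end at ring C6–C7(sp) (Sonogashira) back to a hydroxy-trimethylcyclohexanone.
- Ring ε: trim the side chain back to a C7′ CH2O group, then cut the ring bond C1′–C6′ (CMe2 carbon to the allylic CH). The enabling feature is that C6′ is the γ-carbon of the ring allyl unit C4′=C5′(Me)–C6′: an open-chain (E)-allylsilane with silicon on C4′ offers C6′ as nucleophile to a C1′ tertiary cation made from an isopropenyl group, and loss of silicon fixes the 4′,5′ double bond.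
- Forward order: carbamate → α-silyl boronic ester → Zweifel olefination to the allylsilane → ring ε by the cyclisation → α-cyclocitral → α-ionone → C15 salt → C25 aldehyde; separately enol triflate → enyne ring → C15 tributylphosphonium salt; then union and desilylation.
- Stereochemistry: C4′(Si) comes from (+)-sparteine-mediated lithiation–borylation and is relayed to C6′ (R) by anti SE2′ attack; C3 (R) comes from (4R,6R)-4-hydroxy-2,2,6-trimethylcyclohexanone; C9=C10 (E) comes from the purchased (E)-enynol and the other alkenes from E-selective olefinations.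

Key step: step 6

Assumption: the SMILES is read as all-E (3R,6′R)-crocoxanthin; the carbinol carbon of 19 and the two transient carbons of 12 are stereochemically irrelevant mixtures.

**Route**

Step 1
Reactants: 1 4-methylpent-4-en-1-ol
Product: 2 4-methylpent-4-en-1-yl N,N-di(propan-2-yl)carbamate
Conditions: iPr2NC(O)Cl, Et3N, CH2Cl2, reflux
Reagents that add atoms: N,N-di(propan-2-yl)carbamoyl chloride, SMILES CC(C)N(C(C)C)C(Cl)=O
Why: carbamoylation of the primary alcohol installs the group that directs the asymmetric α-lithiation and later leaves, while the remote 1,1-disubstituted alkene is inert.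

Step 2
Reactants: 2 4-methylpent-4-en-1-yl N,N-di(propan-2-yl)carbamate
Product: 5 dimethyl(phenyl)[(1S)-4-methyl-1-(4,4,5,5-tetramethyl-1,3,2-dioxaborolan-2-yl)pent-4-en-1-yl]silane, via lithiated carbamate 3 (not isolated), via silylboronate complex 4 (not isolated)
Conditions: sBuLi, (+)-sparteine, Et2O, −78 °C; then PhMe2Si–Bpin, −78 °C to reflux
Reagents that add atoms: 2-[dimethyl(phenyl)silyl]-4,4,5,5-tetramethyl-1,3,2-dioxaborolane, SMILES C[Si](C)(c1ccccc1)B1OC(C)(C)C(C)(C)O1
Why: lithiation–borylation, in which the (+)-sparteine–sBuLi complex removes the pro-R α-hydrogen to give configurationally stable 3, boron adds with retention to give 4, and 1,2-migration of silicon from boron to carbon with inversion and loss of the carbamate sets the S carbon that carries both silicon and boron.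

Step 3
Reactants: 6 but-2-yn-1-ol
Product: 8 (2Z)-3-iodobut-2-en-1-ol, via cyclic vinylalanate 7 (not isolated)
Conditions: NaAlH2(OCH2CH2OMe)2 (Red-Al), THF, 0 °C to rt; then I2, −78 to 0 °C; then H2O
Reagents that add atoms: iodine, SMILES II
Why: hydroxyl-directed trans-hydroalumination of the propargylic alcohol places aluminium on C3 cis to the CH2O group in the five-membered alanate 7, and iododealumination with retention gives the Z iodide.

Step 4
Reactants: 8 (2Z)-3-iodobut-2-en-1-ol
Product: 9 {[(2Z)-3-iodobut-2-en-1-yl]oxy}tri(propan-2-yl)silane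
Conditions: iPr3SiCl, imidazole, DMF, rt
Reagents that add atoms: chlorotri(propan-2-yl)silane, SMILES CC(C)[Si](Cl)(C(C)C)C(C)C
Why: silyl ether formation with the bulky triisopropylsilyl group, chosen because it resists oxygen-to-carbon silyl migration in the cis-γ-silyloxy alkenyllithium of the next step and should survive methoxide and the cyclisation medium.

Step 5
Reactants: 9 {[(2Z)-3-iodobut-2-en-1-yl]oxy}tri(propan-2-yl)silane; 5 dimethyl(phenyl)[(1S)-4-methyl-1-(4,4,5,5-tetramethyl-1,3,2-dioxaborolan-2-yl)pent-4-en-1-yl]silane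
Product: 13 {[(2E,4R)-4-[dimethyl(phenyl)silyl]-3,7-dimethylocta-2,7-dien-1-yl]oxy}tri(propan-2-yl)silane, via alkenyllithium 10 (not isolated), via alkenylboronate complex 11 (not isolated), via β-iodoalkyl boronic ester 12 (not isolated)
Conditions: 9, tBuLi, Et2O, −78 °C; then 5, THF, −78 to 0 °C; then I2, MeOH, −78 °C; NaOMe, MeOH, −78 °C to rt
Reagents that add atoms: none
Why: Zweifel olefination, in which iodine triggers 1,2-migration of the α-silyl alkyl group from boron to the alkenyl carbon with retention at the migrating stereocentre (S at boron becomes 4R by a priority change only) and anti elimination of boron and iodine inverts the alkene geometry, so that the alkenyl unit with boron cis to CH2O gives the E allylsilane.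

Step 6
Reactants: 13 {[(2E,4R)-4-[dimethyl(phenyl)silyl]-3,7-dimethylocta-2,7-dien-1-yl]oxy}tri(propan-2-yl)silane
Product: 15 tri(propan-2-yl){[(1R)-2,6,6-trimethylcyclohex-2-en-1-yl]methoxy}silane, via tertiary carbocation 14 (not isolated)
Conditions: [N,N′-bis(3,5-di-tert-butylsalicylidene)cyclohexane-1,2-diaminato]cobalt (5 mol%), N-fluoro-2,4,6-trimethylpyridinium triflate, PhSiH3, PhCF3, 0 °C; then H2O
Reagents that add atoms: none
Why: Proposed new method: a cobalt hydride generated from the Co(salen) complex, the N-fluoropyridinium oxidant and PhSiH3 should transfer a hydrogen atom only to the unhindered isopropenyl group, and oxidative radical–polar crossover through an alkylcobalt species should deliver tertiary carbocation 14 in a buffered medium free of Brønsted acid, which an acid-labile allylsilane needs; the closest known reaction types are the cobalt-catalysed MHAT radical–polar crossover hydrofunctionalisations and polyene cyclisations of 1,1-disubstituted alkenes and the Lewis-acid tert-alkylation of allylsilanes (Hosomi–Sakurai type), which have not been combined. Cation 14 is attacked by the CH terminus of the trisubstituted allylsilane in a 6-endo-trig cation–olefin closure through a chair-like transition state, which forms the bond between the CMe2 carbon and the future ring CH and leaves a tertiary β-silyl cation. The new stereocentre is controlled by the C–Si stereocentre through anti SE2′ attack: the C–Si bond must lie antiperiplanar to the forming C–C bond, and with the E alkene (hydrogen, not the CH2OSi group, cis to the silyl-bearing carbon) the only productive conformer has the tether inside and silicon on the opposite face, a preference reinforced by allylic 1,2-strain with the vinylic methyl, so that 4R should be relayed to 1R even if part of the material closes at the radical stage. Loss of the silyl group from the β-silyl cation then places the ring double bond only in the 2,3 (α) position, with no β or exocyclic isomer. The step needs chemoselective hydrogen-atom transfer (secured by the steric difference between the terminal and the trisubstituted alkene), six- over five-membered closure (secured by the tertiary β-silyl cation that only attack at the CH terminus produces) and suppression of protodesilylation and fluoride capture (secured by the 2,4,6-trimethylpyridine released as buffer and the triflate counter-ion).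

Step 7
Reactants: 15 tri(propan-2-yl){[(1R)-2,6,6-trimethylcyclohex-2-en-1-yl]methoxy}silane
Product: 16 [(1R)-2,6,6-trimethylcyclohex-2-en-1-yl]methanol
Conditions: Bu4NF, THF, rt; then H2O
Reagents that add atoms: none
Why: fluoride-mediated desilylation of the primary silyl ether, with no acid present that could move the ring double bond into the β position and with the stereocentre not involved.

Step 8
Reactants: 16 [(1R)-2,6,6-trimethylcyclohex-2-en-1-yl]methanol
Product: 17 (1R)-2,6,6-trimethylcyclohex-2-ene-1-carbaldehyde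
Conditions: Dess–Martin periodinane, NaHCO3, CH2Cl2, 0 °C
Reagents that add atoms: none
Why: Dess–Martin oxidation under buffered, near-neutral conditions should give the α-stereogenic β,γ-unsaturated aldehyde without enolisation, and the crude aldehyde is used at once.

Step 9
Reactants: 17 (1R)-2,6,6-trimethylcyclohex-2-ene-1-carbaldehyde
Product: 18 (3E)-4-[(1R)-2,6,6-trimethylcyclohex-2-en-1-yl]but-3-en-2-one
Conditions: (MeO)2P(O)CH2C(O)Me, LiCl, iPr2NEt, MeCN, 0 °C to rt
Reagents that add atoms: dimethyl (2-oxopropyl)phosphonate, SMILES COP(=O)(CC(C)=O)OC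
Why: Horner–Wadsworth–Emmons olefination under Masamune–Roush conditions, in which the lithium-chelated ketophosphonate is deprotonated by a weak amine base, should give the E enone while leaving the hindered α-hydrogen of the aldehyde untouched.

Step 10
Reactants: 18 (3E)-4-[(1R)-2,6,6-trimethylcyclohex-2-en-1-yl]but-3-en-2-one
Product: 19 (1E)-3-methyl-1-[(1R)-2,6,6-trimethylcyclohex-2-en-1-yl]penta-1,4-dien-3-ol (both carbinol epimers)
Conditions: CH2=CHMgBr, THF, −78 to 0 °C; then H2O
Reagents that add atoms: vinylmagnesium bromide, SMILES C=C[Mg]Br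
Why: 1,2-addition of the Grignard reagent to the enone carbonyl gives the tertiary bis-allylic alcohol, whose new carbinol centre is irrelevant because it is lost in the next step.

Step 11
Reactants: 19 (1E)-3-methyl-1-[(1R)-2,6,6-trimethylcyclohex-2-en-1-yl]penta-1,4-dien-3-ol
Product: 20 {(2E,4E)-3-methyl-5-[(1R)-2,6,6-trimethylcyclohex-2-en-1-yl]penta-2,4-dien-1-yl}(triphenyl)phosphonium bromide
Conditions: Ph3P·HBr, MeOH, rt
Reagents that add atoms: triphenylphosphine hydrobromide, SMILES [Br-].[PH+](c1ccccc1)(c1ccccc1)c1ccccc1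
Why: acid-promoted ionisation of the tertiary allylic alcohol and capture of the pentadienyl cation by triphenylphosphine at the primary terminus (allylic transposition, the classical route to C15 Wittig salts) should give mainly the 2E salt, the ring CH not being part of the delocalised cation.

Step 12
Reactants: 20 {(2E,4E)-3-methyl-5-[(1R)-2,6,6-trimethylcyclohex-2-en-1-yl]penta-2,4-dien-1-yl}(triphenyl)phosphonium bromide; 21 (2E,4E,6E)-2,7-dimethylocta-2,4,6-trienedial
Product: 23 (2E,4E,6E,8E,10E,12E)-2,7,11-trimethyl-13-[(1R)-2,6,6-trimethylcyclohex-2-en-1-yl]trideca-2,4,6,8,10,12-hexaenal, via phosphonium ylide 22 (not isolated)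
Conditions: 21 (3 equiv), NaOMe, CH2Cl2–MeOH, 0 °C to rt; then I2 (cat.), CH2Cl2, rt, daylight
Reagents that add atoms: none
Why: Wittig olefination of one aldehyde group of the symmetrical dialdehyde, kept in excess to suppress double condensation, followed by iodine-catalysed equilibration of the new C11′=C12′ bond and of any 9′Z material to the all-E C25 aldehyde, which is safe here because the enyne end is not yet present.

Step 13
Reactants: 24 (4R,6R)-4-hydroxy-2,2,6-trimethylcyclohexan-1-one
Product: 25 (4R,6R)-4-[(tert-butyldimethylsilyl)oxy]-2,2,6-trimethylcyclohexan-1-one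
Conditions: tBuMe2SiCl, imidazole, DMF, rt
Reagents that add atoms: tert-butyl(chloro)dimethylsilane, SMILES CC(C)(C)[Si](C)(C)Cl
Why: silyl protection of the secondary alcohol, which carries the future C3 stereocentre, before enolate and palladium chemistry.

Step 14
Reactants: 25 (4R,6R)-4-[(tert-butyldimethylsilyl)oxy]-2,2,6-trimethylcyclohexan-1-one
Product: 27 (4R)-4-[(tert-butyldimethylsilyl)oxy]-2,6,6-trimethylcyclohex-1-en-1-yl trifluoromethanesulfonate, via lithium enolate 26 (not isolated)
Conditions: LDA, THF, −78 to 0 °C; then PhNTf2, 0 °C to rt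
Reagents that add atoms: N-phenylbis(trifluoromethanesulfonimide), SMILES O=S(=O)(N(c1ccccc1)S(=O)(=O)C(F)(F)F)C(F)(F)F
Why: enolisation can occur only toward the methyl-bearing α-carbon because the other α-carbon is quaternary, and O-triflation of the enolate gives the tetrasubstituted enol triflate with loss of the C6 stereocentre and retention of the silyloxy centre.

Step 15
Reactants: 27 (4R)-4-[(tert-butyldimethylsilyl)oxy]-2,6,6-trimethylcyclohex-1-en-1-yl trifluoromethanesulfonate; 28 (2E)-3-methylpent-2-en-4-yn-1-ol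
Product: 29 (2E)-5-[(4R)-4-[(tert-butyldimethylsilyl)oxy]-2,6,6-trimethylcyclohex-1-en-1-yl]-3-methylpent-2-en-4-yn-1-ol
Conditions: Pd(PPh3)4, CuI, iPr2NH, DMF, rt
Reagents that add atoms: none
Why: Sonogashira coupling of the enol triflate with the terminal alkyne forms the ring C(sp2)–C(sp) bond and carries the E trisubstituted alkene of the enynol unchanged into the product.

Step 16
Reactants: 29 (2E)-5-[(4R)-4-[(tert-butyldimethylsilyl)oxy]-2,6,6-trimethylcyclohex-1-en-1-yl]-3-methylpent-2-en-4-yn-1-ol
Product: 31 tributyl{(2E)-5-[(4R)-4-[(tert-butyldimethylsilyl)oxy]-2,6,6-trimethylcyclohex-1-en-1-yl]-3-methylpent-2-en-4-yn-1-yl}phosphonium bromide, via allylic bromide 30 (not isolated)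
Conditions: CBr4, Bu3P, CH2Cl2, −20 to 0 °C; then Bu3P, rt
Reagents that add atoms: carbon tetrabromide, SMILES BrC(Br)(Br)Br; tributylphosphine, SMILES CCCCP(CCCC)CCCC
Why: Appel bromination of the primary allylic alcohol by direct SN2 displacement, which avoids an allyl cation and so keeps the E geometry next to the alkyne, followed by quaternisation of tributylphosphine, chosen because its allylic ylides give E alkenes under kinetic control.

Step 17
Reactants: 31 tributyl{(2E)-5-[(4R)-4-[(tert-butyldimethylsilyl)oxy]-2,6,6-trimethylcyclohex-1-en-1-yl]-3-methylpent-2-en-4-yn-1-yl}phosphonium bromide; 23 (2E,4E,6E,8E,10E,12E)-2,7,11-trimethyl-13-[(1R)-2,6,6-trimethylcyclohex-2-en-1-yl]trideca-2,4,6,8,10,12-hexaenal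
Product: 33 tert-butyldimethylsilyl ether of (3R,6′R)-7,8-didehydro-β,ε-caroten-3-ol, via tributylphosphonium ylide 32 (not isolated)
Conditions: KOtBu, THF, −78 °C; then 23, −78 to 0 °C, dark
Reagents that add atoms: none
Why: Wittig olefination with the semi-stabilised trialkylphosphonium ylide should form C11=C12 E-selectively, which matters because the 9Z isomers of 7,8-didehydro polyenes are thermodynamically competitive and a final iodine equilibration is therefore excluded.

Step 18
Reactants: 33 tert-butyldimethylsilyl ether of (3R,6′R)-7,8-didehydro-β,ε-caroten-3-ol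
Product: 34 (3R,6′R)-7,8-didehydro-β,ε-caroten-3-ol (crocoxanthin)
Conditions: Bu4NF, AcOH, THF, 0 °C to rt, dark
Reagents that add atoms: none
Why: fluoride-mediated cleavage of the secondary silyl ether under buffered conditions should release the C3 alcohol without touching the polyene or either stereocentre.

**Compound list**

1 | 4-methylpent-4-en-1-ol | CC(=C)CCCO | starting material
2 | 4-methylpent-4-en-1-yl N,N-di(propan-2-yl)carbamate | CC(=C)CCCOC(=O)N(C(C)C)C(C)C | intermediate
3 | (1R)-1-lithio-4-methylpent-4-en-1-yl N,N-di(propan-2-yl)carbamate (sparteine complex) | CC(=C)CC[C@@H]([Li])OC(=O)N(C(C)C)C(C)C | intermediate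
4 | lithium silylboronate complex of 3 with the silylboronic ester (1R) | [Li+].CC(=C)CC[C@@H]([B-]1([Si](C)(C)c2ccccc2)OC(C)(C)C(C)(C)O1)OC(=O)N(C(C)C)C(C)C | intermediate
5 | dimethyl(phenyl)[(1S)-4-methyl-1-(4,4,5,5-tetramethyl-1,3,2-dioxaborolan-2-yl)pent-4-en-1-yl]silane | CC(=C)CC[C@@H]([Si](C)(C)c1ccccc1)B1OC(C)(C)C(C)(C)O1 | intermediate
6 | but-2-yn-1-ol | CC#CCO | starting material
7 | sodium 2,2-bis(2-methoxyethoxy)-3-methyl-2,5-dihydro-1,2-oxaluminol-2-uide (cyclic vinylalanate) | CC1=CCO[Al-]1(OCCOC)OCCOC.[Na+] | intermediate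
8 | (2Z)-3-iodobut-2-en-1-ol | C/C(I)=C/CO | intermediate
9 | {[(2Z)-3-iodobut-2-en-1-yl]oxy}tri(propan-2-yl)silane | C/C(I)=C/CO[Si](C(C)C)(C(C)C)C(C)C | intermediate
10 | [4-{[tri(propan-2-yl)silyl]oxy}but-2-en-2-yl]lithium, lithium cis to CH2OSi | C/C([Li])=C/CO[Si](C(C)C)(C(C)C)C(C)C | intermediate
11 | lithium alkenylboronate complex of 5 and 10 (boron cis to CH2OSi) | [Li+].CC(=C)CC[C@@H]([Si](C)(C)c1ccccc1)[B-]1(/C(C)=C\CO[Si](C(C)C)(C(C)C)C(C)C)OC(C)(C)C(C)(C)O1 | intermediate
12 | β-iodoalkyl boronic ester from anti addition of the migrating group and iodine (mixture at the two transient carbons) | CC(=C)CC[C@@H]([Si](C)(C)c1ccccc1)C(C)(B1OC(C)(C)C(C)(C)O1)C(I)CO[Si](C(C)C)(C(C)C)C(C)C | intermediate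
13 | {[(2E,4R)-4-[dimethyl(phenyl)silyl]-3,7-dimethylocta-2,7-dien-1-yl]oxy}tri(propan-2-yl)silane | CC(=C)CC[C@@H]([Si](C)(C)c1ccccc1)/C(C)=C/CO[Si](C(C)C)(C(C)C)C(C)C | intermediate
14 | tertiary carbocation from 13 (2-methyl-2-yl cation at the former isopropenyl carbon) | C[C+](C)CC[C@@H]([Si](C)(C)c1ccccc1)/C(C)=C/CO[Si](C(C)C)(C(C)C)C(C)C | intermediate
15 | tri(propan-2-yl){[(1R)-2,6,6-trimethylcyclohex-2-en-1-yl]methoxy}silane | CC1=CCCC(C)(C)[C@H]1CO[Si](C(C)C)(C(C)C)C(C)C | intermediate
16 | [(1R)-2,6,6-trimethylcyclohex-2-en-1-yl]methanol ((R)-α-cyclogeraniol) | CC1=CCCC(C)(C)[C@H]1CO | intermediate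
17 | (1R)-2,6,6-trimethylcyclohex-2-ene-1-carbaldehyde ((R)-α-cyclocitral) | CC1=CCCC(C)(C)[C@H]1C=O | intermediate
18 | (3E)-4-[(1R)-2,6,6-trimethylcyclohex-2-en-1-yl]but-3-en-2-one ((R)-α-ionone) | CC1=CCCC(C)(C)[C@H]1/C=C/C(C)=O | intermediate
19 | (1E)-3-methyl-1-[(1R)-2,6,6-trimethylcyclohex-2-en-1-yl]penta-1,4-dien-3-ol (both carbinol epimers) | CC1=CCCC(C)(C)[C@H]1/C=C/C(C)(O)C=C | intermediate
20 | {(2E,4E)-3-methyl-5-[(1R)-2,6,6-trimethylcyclohex-2-en-1-yl]penta-2,4-dien-1-yl}(triphenyl)phosphonium bromide | CC1=CCCC(C)(C)[C@H]1/C=C/C(C)=C/C[P+](c1ccccc1)(c1ccccc1)c1ccccc1.[Br-] | intermediate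
21 | (2E,4E,6E)-2,7-dimethylocta-2,4,6-trienedial | O=C/C(C)=C/C=C/C=C(\C)C=O | starting material
22 | triphenylphosphonium ylide of 20 | CC1=CCCC(C)(C)[C@H]1/C=C/C(C)=C/C=P(c1ccccc1)(c1ccccc1)c1ccccc1 | intermediate
23 | (2E,4E,6E,8E,10E,12E)-2,7,11-trimethyl-13-[(1R)-2,6,6-trimethylcyclohex-2-en-1-yl]trideca-2,4,6,8,10,12-hexaenal | CC1=CCCC(C)(C)[C@H]1/C=C/C(C)=C/C=C/C(C)=C/C=C/C=C(C)/C=O | intermediate
24 | (4R,6R)-4-hydroxy-2,2,6-trimethylcyclohexan-1-one | O=C1[C@H](C)C[C@@H](O)CC1(C)C | starting material
25 | (4R,6R)-4-[(tert-butyldimethylsilyl)oxy]-2,2,6-trimethylcyclohexan-1-one | O=C1[C@H](C)C[C@@H](O[Si](C)(C)C(C)(C)C)CC1(C)C | intermediate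
26 | lithium (4R)-4-[(tert-butyldimethylsilyl)oxy]-2,6,6-trimethylcyclohex-1-en-1-olate | [Li]OC1=C(C)C[C@@H](O[Si](C)(C)C(C)(C)C)CC1(C)C | intermediate
27 | (4R)-4-[(tert-butyldimethylsilyl)oxy]-2,6,6-trimethylcyclohex-1-en-1-yl trifluoromethanesulfonate | O=S(=O)(OC1=C(C)C[C@@H](O[Si](C)(C)C(C)(C)C)CC1(C)C)C(F)(F)F | intermediate
28 | (2E)-3-methylpent-2-en-4-yn-1-ol | C#C/C(C)=C/CO | starting material
29 | (2E)-5-[(4R)-4-[(tert-butyldimethylsilyl)oxy]-2,6,6-trimethylcyclohex-1-en-1-yl]-3-methylpent-2-en-4-yn-1-ol | OC/C=C(\C)C#CC1=C(C)C[C@@H](O[Si](C)(C)C(C)(C)C)CC1(C)C | intermediate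
30 | {[(1R)-4-[(3E)-5-bromo-3-methylpent-3-en-1-yn-1-yl]-3,5,5-trimethylcyclohex-3-en-1-yl]oxy}(tert-butyl)dimethylsilane | BrC/C=C(\C)C#CC1=C(C)C[C@@H](O[Si](C)(C)C(C)(C)C)CC1(C)C | intermediate
31 | tributyl{(2E)-5-[(4R)-4-[(tert-butyldimethylsilyl)oxy]-2,6,6-trimethylcyclohex-1-en-1-yl]-3-methylpent-2-en-4-yn-1-yl}phosphonium bromide | CCCC[P+](CCCC)(CCCC)C/C=C(\C)C#CC1=C(C)C[C@@H](O[Si](C)(C)C(C)(C)C)CC1(C)C.[Br-] | intermediate
32 | tributylphosphonium ylide of 31 | CCCCP(CCCC)(CCCC)=C/C=C(\C)C#CC1=C(C)C[C@@H](O[Si](C)(C)C(C)(C)C)CC1(C)C | intermediate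
33 | tert-butyldimethylsilyl ether of (3R,6′R)-7,8-didehydro-β,ε-caroten-3-ol | CC1=CCCC(C)(C)[C@H]1/C=C/C(C)=C/C=C/C(C)=C/C=C/C=C(C)/C=C/C=C(\C)C#CC1=C(C)C[C@@H](O[Si](C)(C)C(C)(C)C)CC1(C)C | intermediate
34 | (3R,6′R)-7,8-didehydro-β,ε-caroten-3-ol (crocoxanthin, CNP0322200.1) | CC1=CCCC(C)(C)[C@H]1/C=C/C(C)=C/C=C/C(C)=C/C=C/C=C(C)/C=C/C=C(\C)C#CC1=C(C)C[C@@H](O)CC1(C)C | target

**Step count and risks**

Total step count: 18. Longest linear sequence: 12 steps (1, 2, 5, 6, 7, 8, 9, 10, 11, 12, 17, 18).

Steps most likely to fail: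

1. Step 6 (carries the new-method label). What may go wrong: protodesilylation of the allylsilane or 1,4-elimination of silane and silyl ether, reversible hydrogen-atom transfer that isomerises the isopropenyl group, capture of the tertiary centre by fluoride or hydride before ring closure, or closure at the radical stage with lower facial selectivity. The fallback uses known chemistry only, sets out from 13 and comes back at 15. Mukaiyama hydration of the isopropenyl group (Co(acac)2, PhSiH3, O2, iPrOH, rt) should give the tertiary alcohol (5R,6E)-5-[dimethyl(phenyl)silyl]-2,6-dimethyl-8-{[tri(propan-2-yl)silyl]oxy}oct-6-en-2-ol F1. Ionisation of F1 with TiCl4 and 2,6-di-tert-butyl-4-methylpyridine in CH2Cl2 at −78 °C regenerates cation 14 in a purely polar way, and the intramolecular Hosomi–Sakurai tert-alkylation should close it to 15 with the same anti SE2′ relay.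

2. Step 9. What may go wrong: enolisation of the α-stereogenic β,γ-unsaturated aldehyde under the basic olefination conditions, which would epimerise the ring CH or move the ring double bond into conjugation, together with slow addition to the hindered carbonyl group. The fallback sets out from 17 and comes back at 18. Non-basic Takai iodo-olefination (CrCl2, CHI3, THF, 0 °C) should give (6R)-6-[(E)-2-iodoethenyl]-1,5,5-trimethylcyclohex-1-ene F2. Iodine–lithium exchange (tBuLi, Et2O, −78 °C) gives {(E)-2-[(1R)-2,6,6-trimethylcyclohex-2-en-1-yl]ethenyl}lithium F3, which is acylated with N-methoxy-N-methylacetamide to give 18.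

3. Step 17. What may go wrong: incomplete E selectivity at the new C11=C12 bond and scrambling of the C9=C10 geometry in the delocalised ylide, neither of which can be repaired by equilibration, and incomplete ylide formation from the weakly acidic trialkylphosphonium salt. The fallback replaces the ylide by a phosphonate carbanion, sets out from 29 (through bromide 30) and comes back at 33. Bromide 30, made with CBr4 and PPh3 and isolated, is converted by Michaelis–Becker reaction with sodium diethyl phosphite (THF, 0 °C to rt) into diethyl {(2E)-5-[(4R)-4-[(tert-butyldimethylsilyl)oxy]-2,6,6-trimethylcyclohex-1-en-1-yl]-3-methylpent-2-en-4-yn-1-yl}phosphonate F4. Deprotonation with NaHMDS (THF, −78 °C) gives the sodium phosphonate carbanion F5, and Horner–Wadsworth–Emmons reaction with 23 should give 33 with thermodynamic E preference at the new bond.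

Further compounds
F1 | step 6 | (5R,6E)-5-[dimethyl(phenyl)silyl]-2,6-dimethyl-8-{[tri(propan-2-yl)silyl]oxy}oct-6-en-2-ol | CC(C)(O)CC[C@@H]([Si](C)(C)c1ccccc1)/C(C)=C/CO[Si](C(C)C)(C(C)C)C(C)C
F2 | step 9 | (6R)-6-[(E)-2-iodoethenyl]-1,5,5-trimethylcyclohex-1-ene | CC1=CCCC(C)(C)[C@H]1/C=C/I
F3 | step 9 | {(E)-2-[(1R)-2,6,6-trimethylcyclohex-2-en-1-yl]ethenyl}lithium | CC1=CCCC(C)(C)[C@H]1/C=C/[Li]
F4 | step 17 | diethyl {(2E)-5-[(4R)-4-[(tert-butyldimethylsilyl)oxy]-2,6,6-trimethylcyclohex-1-en-1-yl]-3-methylpent-2-en-4-yn-1-yl}phosphonate | CCOP(=O)(OCC)C/C=C(\C)C#CC1=C(C)C[C@@H](O[Si](C)(C)C(C)(C)C)CC1(C)C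
F5 | step 17 | sodium salt of the α-carbanion of phosphonate F4 | [Na+].CCOP(=O)(OCC)[CH-]/C=C(\C)C#CC1=C(C)C[C@@H](O[Si](C)(C)C(C)(C)C)CC1(C)C
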